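**Retrosynthetic overview**
- Theasinensin B comes from its undeca-O-benzyl ether by global hydrogenolysis.
- The biaryl C–C bond comes from a [3,3]-sigmatropic (aromatic Claisen) rearrangement of a mixed aryl benzyl orthoquinone monoketal. The ketal is made from a dearomatised ring B (gallate half) and a ring B monophenol (other half).
- Both halves come from one monophenol, 5,7,4',5'-tetra-O-benzyl-epigallocatechin. The gallate half is its 3-O-ester with tri-O-benzylgallic acid.
- The monophenol comes from (−)-epigallocatechin by masking the 3',4'-diol as a ketal, benzylating, unmasking, and benzylating the central 4'-OH.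
- No ring is built. Rings A, B and C of both halves and all four stereocentres are bought. Ring B of the gallate half is dearomatised and rearomatised around the key step.

**Assumption:** the SMILES fixes the four sp3 centres (2R,3R in each flavan unit) but not the biaryl axis. Natural theasinensin B has the R axis, so the R atropisomer of 12 is carried on. Compounds 1 and 6 are taken as commercial.

**Step 1**
Reactants: 1 (−)-epigallocatechin, (2R,3R)-2-(3,4,5-trihydroxyphenyl)chroman-3,5,7-triol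
Product: 3 5,7,5'-tri-O-benzyl-3',4'-O-(diphenylmethylene)-(−)-epigallocatechin (2R,3R; 3-OH free), via 3',4'-O-diphenylmethylene-epigallocatechin 2 (not isolated)
Conditions: Ph2CCl2 (1.2 equiv), K2CO3 (8 equiv), MeCN, Ar, rt, 16 h; then BnBr (3.3 equiv), DMF, rt, 24 h
Reagents that add atoms: dichlorodiphenylmethane, ClC(Cl)(c1ccccc1)c1ccccc1; benzyl bromide, BrCc1ccccc1
Why: Double Williamson-type O-alkylation by Ph2CCl2 gives a stable product only where two phenols are vicinal (five-membered benzodioxole), so it ties up one 3',4'-pair of ring B (the two pairs are equivalent), after which Williamson benzylation in the same pot caps the three isolated phenols while carbonate is too weak to ionise the 3-OH and no bond to C2 or C3 is touched.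

**Step 2**
Reactants: 3 5,7,5'-tri-O-benzyl-3',4'-O-(diphenylmethylene)-(−)-epigallocatechin
Product: 4 5,7,5'-tri-O-benzyl-(−)-epigallocatechin (free 3',4'-catechol and 3-OH; 2R,3R)
Conditions: TFA/H2O/CH2Cl2 (1:0.2:10), Ar, 0 °C to rt, 1 h
Reagents that add atoms: none
Why: Acid-catalysed ketal hydrolysis runs through the diphenyl(aryloxy)carbenium ion, which is far easier to reach at 0 °C than any cation from the aryl benzyl ethers or from ring C, so only benzophenone is lost and C2 and C3 are retained.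

**Step 3**
Reactants: 4 5,7,5'-tri-O-benzyl-(−)-epigallocatechin
Product: 5 5,7,4',5'-tetra-O-benzyl-(−)-epigallocatechin (free outer 3'-OH and 3-OH; 2R,3R)
Conditions: BnBr (1.0 equiv), Li2CO3 (1.1 equiv), DMF, Ar, 40 °C
Reagents that add atoms: benzyl bromide, BrCc1ccccc1
Why: This is an acidity-controlled Williamson mono-etherification in which the central 4'-OH, flanked by two oxygen substituents and hydrogen-bonded by the 3'-OH in its anion, is the more acidic phenol and is the one ionised and benzylated by one equivalent of weak base, leaving the outer 3'-OH next to the free C2'-H open, with no stereocentre involved.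

**Step 4**
Reactants: 5 5,7,4',5'-tetra-O-benzyl-(−)-epigallocatechin; 6 3,4,5-tris(benzyloxy)benzoic acid
Product: 8 5,7,4',5'-tetra-O-benzyl-(−)-epigallocatechin 3-O-[3,4,5-tris(benzyloxy)benzoate] (free 3'-OH; 2R,3R), via bis-gallate diester 7 (not isolated)
Conditions: 6 (2.4 equiv), N,N'-dicyclohexylcarbodiimide (DCC, 2.4 equiv), 4-(dimethylamino)pyridine (0.3 equiv), CH2Cl2, rt, 16 h; then pyrrolidine (4 equiv), rt, 1 h
Reagents that add atoms: 3,4,5-tris(benzyloxy)benzoic acid (6), OC(=O)c1cc(OCc2ccccc2)c(OCc2ccccc2)c(OCc2ccccc2)c1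
Why: Steglich esterification acylates the phenol and the hindered axial 3-OH at oxygen (retention at C3), and the chemoselective aminolysis that follows cleaves only the activated aryl ester because phenoxide is a far better leaving group than the secondary alkoxide.

**Step 5**
Reactants: 8 5,7,4',5'-tetra-O-benzyl-(−)-epigallocatechin 3-O-[3,4,5-tris(benzyloxy)benzoate]; 5 5,7,4',5'-tetra-O-benzyl-(−)-epigallocatechin
Product: 12 undeca-O-benzyl-theasinensin B (C6' of the gallate half bonded to C2' of the other half; free 3'-OH on each ring B; free 3-OH on the non-galloylated half; both flavan units 2R,3R; R axis), via orthoquinol acetate 9 (not isolated), via mixed aryl benzyl ketal 10 (not isolated), via bis-cyclohexadienone 11 (not isolated)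
Conditions: PhI(OAc)2 (1.0 equiv), CH2Cl2, −40 to 0 °C; then 5 (1.5 equiv), (PhO)2P(O)OH (10 mol %), 4 Å MS, −40 °C to rt; atropisomers separated on SiO2
Reagents that add atoms: (diacetoxyiodo)benzene, CC(=O)OI(OC(C)=O)c1ccccc1 (its acetoxy group sits in 9 only; no atom of it is left in 12)
Why: Wessely-type oxidative dearomatisation puts acetate on the benzyloxy-bearing C4' next to the phenol of 8, acid-catalysed exchange of this leaving group for the 3'-OH of 5 gives an aryl cyclohexadienyl ether, and its aromatic Claisen ([3,3]-sigmatropic) rearrangement across C2'=C3'–O–C4'–C5'=C6' forms the hindered C2'–C6' bond in a six-membered transition state driven by double tautomerisation of 11 to two phenols, while the biaryl axis, the only new stereo-element, is set by centre-to-axis transfer under control of the two (2R)-chromanyl groups flanking the new bond and the atropisomers are separable diastereomers.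

**Step 6**
Reactants: 12 undeca-O-benzyl-theasinensin B
Product: 13 theasinensin B
Conditions: H2 (1 atm), Pd(OH)2/C, THF/MeOH (1:1), rt; filtered under Ar, Sephadex LH-20
Reagents that add atoms: none
Why: Catalytic hydrogenolysis cleaves all eleven benzylic O–CH2Ph bonds under neutral conditions that leave the gallate ester, the fourfold ortho-substituted axis, the C2–O1 bonds and the four stereocentres untouched.

**Compound list**
1 | (−)-epigallocatechin (2R,3R) | O[C@@H]1Cc2c(O)cc(O)cc2O[C@@H]1c1cc(O)c(O)c(O)c1 | starting material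
2 | 3',4'-O-(diphenylmethylene)-(−)-epigallocatechin (not isolated) | O[C@@H]1Cc2c(O)cc(O)cc2O[C@@H]1c1cc(O)c2OC(c3ccccc3)(c3ccccc3)Oc2c1 | intermediate
3 | 5,7,5'-tri-O-benzyl-3',4'-O-(diphenylmethylene)-(−)-epigallocatechin | O[C@@H]1Cc2c(OCc3ccccc3)cc(OCc3ccccc3)cc2O[C@@H]1c1cc(OCc2ccccc2)c2OC(c3ccccc3)(c3ccccc3)Oc2c1 | intermediate
4 | 5,7,5'-tri-O-benzyl-(−)-epigallocatechin (3',4'-catechol) | O[C@@H]1Cc2c(OCc3ccccc3)cc(OCc3ccccc3)cc2O[C@@H]1c1cc(O)c(O)c(OCc2ccccc2)c1 | intermediate
5 | 5,7,4',5'-tetra-O-benzyl-(−)-epigallocatechin (free 3'-OH, 3-OH) | O[C@@H]1Cc2c(OCc3ccccc3)cc(OCc3ccccc3)cc2O[C@@H]1c1cc(O)c(OCc2ccccc2)c(OCc2ccccc2)c1 | intermediate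
6 | 3,4,5-tris(benzyloxy)benzoic acid | OC(=O)c1cc(OCc2ccccc2)c(OCc2ccccc2)c(OCc2ccccc2)c1 | starting material
7 | 3-O,3'-O-bis[3,4,5-tris(benzyloxy)benzoyl]-5,7,4',5'-tetra-O-benzyl-(−)-epigallocatechin (not isolated) | O=C(O[C@@H]1Cc2c(OCc3ccccc3)cc(OCc3ccccc3)cc2O[C@@H]1c1cc(OC(=O)c2cc(OCc3ccccc3)c(OCc3ccccc3)c(OCc3ccccc3)c2)c(OCc2ccccc2)c(OCc2ccccc2)c1)c1cc(OCc2ccccc2)c(OCc2ccccc2)c(OCc2ccccc2)c1 | intermediate
8 | 5,7,4',5'-tetra-O-benzyl-(−)-epigallocatechin 3-O-[3,4,5-tris(benzyloxy)benzoate] (free 3'-OH) | O=C(O[C@@H]1Cc2c(OCc3ccccc3)cc(OCc3ccccc3)cc2O[C@@H]1c1cc(O)c(OCc2ccccc2)c(OCc2ccccc2)c1)c1cc(OCc2ccccc2)c(OCc2ccccc2)c(OCc2ccccc2)c1 | intermediate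
9 | orthoquinol acetate of 8: ring B is a 4'-acetoxy-4',5'-bis(benzyloxy)cyclohexa-dienone with C3'=O (C4' epimers, not isolated) | O=C(O[C@@H]1Cc2c(OCc3ccccc3)cc(OCc3ccccc3)cc2O[C@@H]1C1=CC(=O)C(OCc2ccccc2)(OC(C)=O)C(OCc2ccccc2)=C1)c1cc(OCc2ccccc2)c(OCc2ccccc2)c(OCc2ccccc2)c1 | intermediate
10 | mixed ketal: the acetate of 9 replaced by the 3'-O of 5 (C4' epimers, not isolated) | O=C(O[C@@H]1Cc2c(OCc3ccccc3)cc(OCc3ccccc3)cc2O[C@@H]1C1=CC(=O)C(OCc2ccccc2)(Oc2cc([C@H]3Oc4cc(OCc5ccccc5)cc(OCc5ccccc5)c4C[C@H]3O)cc(OCc3ccccc3)c2OCc2ccccc2)C(OCc2ccccc2)=C1)c1cc(OCc2ccccc2)c(OCc2ccccc2)c(OCc2ccccc2)c1 | intermediate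
11 | bis-cyclohexadienone from the [3,3] shift: new C6'–C2' bond between two transient sp3 CH carbons (not isolated) | O=C(O[C@@H]1Cc2c(OCc3ccccc3)cc(OCc3ccccc3)cc2O[C@@H]1C1=CC(=O)C(OCc2ccccc2)=C(OCc2ccccc2)C1C1C(=O)C(OCc2ccccc2)=C(OCc2ccccc2)C=C1[C@H]1Oc2cc(OCc3ccccc3)cc(OCc3ccccc3)c2C[C@H]1O)c1cc(OCc2ccccc2)c(OCc2ccccc2)c(OCc2ccccc2)c1 | intermediate
12 | undeca-O-benzyl-theasinensin B (R axis, not encoded in SMILES) | O=C(O[C@@H]1Cc2c(OCc3ccccc3)cc(OCc3ccccc3)cc2O[C@@H]1c1cc(O)c(OCc2ccccc2)c(OCc2ccccc2)c1-c1c([C@H]2Oc3cc(OCc4ccccc4)cc(OCc4ccccc4)c3C[C@H]2O)cc(OCc2ccccc2)c(OCc2ccccc2)c1O)c1cc(OCc2ccccc2)c(OCc2ccccc2)c(OCc2ccccc2)c1 | intermediate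
13 | theasinensin B | O=C(O[C@@H]1Cc2c(O)cc(O)cc2O[C@@H]1c1cc(O)c(O)c(O)c1-c1c([C@H]2Oc3cc(O)cc(O)c3C[C@H]2O)cc(O)c(O)c1O)c1cc(O)c(O)c(O)c1 | target

**Total step count:** 6. **Longest linear sequence:** 6 (1 → 3 → 4 → 5 → 8 → 12 → 13; compound 5 enters twice).

**Steps most likely to fail**

1. **Step 5.**
   - *Risks:* The benzylated rings A (C6/C8) can attack the cation from 9 in a Friedel–Crafts reaction. Compound 9 can lose its identity by acetate migration or Diels–Alder dimerisation. The new bond is flanked by four ortho groups. The R/S ratio at the axis is not predictable.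
   - *Mitigating point:* a stray C–C bond through C6' of 5 would still give 13 after debenzylation, because ring B becomes symmetric.
   - *Fallback:* it sets out from 8 and 5 and comes back at 13. Oxidise 8 with PhI(OAc)2 in wet MeCN. Water, not acetate, then adds to C4', and the hemiketal loses benzyl alcohol to give the 5'-O-benzyl orthoquinone gallate F1. Add 5 to F1 as a carbon nucleophile in a plain ionic conjugate addition (CF3CH2OH, rt, no oxygen tether). Finish with aqueous Na2S2O4 to return any over-oxidised biaryl quinone, and isolate the deca-O-benzyl biaryl catechol F2. Hydrogenolysis of F2 under the conditions of step 6 gives 13.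

2. **Step 3.**
   - *Risks:* The acidity gap between the 4'-OH and the 3'-OH may be too small. The result would be the useless 3'-O-benzyl isomer and the perbenzyl ether.
   - *Fallback:* it sets out from 4 and comes back at 5, and it replaces acidity control by steric control with a blocking group that cannot migrate. Treat 4 with 2-nitrobenzenesulfonyl chloride (1.0 equiv), iPr2NEt, CH2Cl2, −20 °C. This sulfonylates the unhindered outer phenol to give the 3'-O-nosylate F3. BnBr/K2CO3/DMF benzylates the remaining 4'-OH to give the 3'-O-nosyl-4'-O-benzyl ether F4. PhSH/K2CO3/DMF removes the nosyl group by ipso-substitution and gives 5.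

3. **Step 1.**
   - *Risks:* The free pyrogallol under carbonate is prone to air oxidation, C2 epimerisation and C-benzylation of ring A. Ketal formation with Ph2CCl2 may stall.
   - *Fallback:* it sets out from 1 and comes back at 4, so it also replaces the acidic step 2. Treat 1 with tBu2SiCl2, Et3N, MeCN, rt to tie the 3',4'-diol up as the 3',4'-O-(di-tert-butylsilylene)-epigallocatechin F5. BnBr/K2CO3/DMF gives the 5,7,5'-tri-O-benzyl silylene F6. Et3N·3HF in THF removes the silylene under near-neutral conditions and gives 4.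

**Further compounds**
F1 | step 5 | 5'-O-benzyl 3',4'-orthoquinone of 5,7-di-O-benzyl-epigallocatechin 3-O-[3,4,5-tris(benzyloxy)benzoate] | O=C(O[C@@H]1Cc2c(OCc3ccccc3)cc(OCc3ccccc3)cc2O[C@@H]1C1=CC(=O)C(=O)C(OCc2ccccc2)=C1)c1cc(OCc2ccccc2)c(OCc2ccccc2)c(OCc2ccccc2)c1
F2 | step 5 | deca-O-benzyl-theasinensin B with a free 3',4'-catechol on ring B of the gallate half | O=C(O[C@@H]1Cc2c(OCc3ccccc3)cc(OCc3ccccc3)cc2O[C@@H]1c1cc(O)c(O)c(OCc2ccccc2)c1-c1c([C@H]2Oc3cc(OCc4ccccc4)cc(OCc4ccccc4)c3C[C@H]2O)cc(OCc2ccccc2)c(OCc2ccccc2)c1O)c1cc(OCc2ccccc2)c(OCc2ccccc2)c(OCc2ccccc2)c1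
F3 | step 3 | 5,7,5'-tri-O-benzyl-3'-O-(2-nitrobenzenesulfonyl)-(−)-epigallocatechin | O[C@@H]1Cc2c(OCc3ccccc3)cc(OCc3ccccc3)cc2O[C@@H]1c1cc(OS(=O)(=O)c2ccccc2[N+](=O)[O-])c(O)c(OCc2ccccc2)c1
F4 | step 3 | 5,7,4',5'-tetra-O-benzyl-3'-O-(2-nitrobenzenesulfonyl)-(−)-epigallocatechin | O[C@@H]1Cc2c(OCc3ccccc3)cc(OCc3ccccc3)cc2O[C@@H]1c1cc(OS(=O)(=O)c2ccccc2[N+](=O)[O-])c(OCc2ccccc2)c(OCc2ccccc2)c1
F5 | step 1 | 3',4'-O-(di-tert-butylsilylene)-(−)-epigallocatechin | O[C@@H]1Cc2c(O)cc(O)cc2O[C@@H]1c1cc(O)c2O[Si](C(C)(C)C)(C(C)(C)C)Oc2c1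
F6 | step 1 | 5,7,5'-tri-O-benzyl-3',4'-O-(di-tert-butylsilylene)-(−)-epigallocatechin | O[C@@H]1Cc2c(OCc3ccccc3)cc(OCc3ccccc3)cc2O[C@@H]1c1cc(OCc2ccccc2)c2O[Si](C(C)(C)C)(C(C)(C)C)Oc2c1
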